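**Plan**
1. Retrosynthetically, the five phenol protecting groups are removed and the C5 arm is taken back from CH2CH2 to an (E)-CH=CH, which gives a protected stilbene.
2. Ring A is numbered C1 (OMe), C2 (benzyl), C3 (OH), C4 (benzyl), C5 (arylethyl), C6 (benzyl). C5 with its two-carbon arm lies between identical benzyls on C4 and C6, the ipso and both ortho positions of an aryl iodide, so the bonds C4–CH2, C6–CH2 and C5–CH= are cut together in one palladium/norbornene (Catellani) step.
3. The C5 iodide is traced through a C5 boronate to the C5–H arene, whose C2–CH2 bond is cut to the C2 aryllithium of MOM-protected 3-methoxyphenol and a 4-oxybenzyl bromide.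
4. Forward: the C2 benzyl is attached first, iodine is placed on C5, the three-component step adds the C4 and C6 benzyls and the C5 styryl arm, and hydrogenation followed by acid finishes the route; no ring is formed at any stage.
5. The target has no stereocentre; the only stereo-element made, the E alkene of the key step, is erased by the hydrogenation.

Key step: step 9

Remark on protecting groups: the partners of step 9 carry benzyl ethers, which tolerate hot carbonate and leave in the same hydrogenation that saturates the alkene. The C2 benzyl and the C3 oxygen carry MOM ethers, which direct the lithiation, offer the iridium catalyst no unhindered aryl C–H and leave together in acid. Compounds 1, 5, 11 and 13 are assumed to be purchased.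

**Step 1**
Reactants: 1 4-hydroxybenzaldehyde
Product: 2 4-(methoxymethoxy)benzaldehyde
Conditions: MOMCl, K2CO3, acetone, 0 °C to rt
Reagents that add atoms: chloromethyl methyl ether, COCCl
Why: O-alkylation of the acidic phenol (Williamson-type MOM ether formation) should be clean because the aldehyde is inert to carbonate and the chloromethyl ether.

**Step 2**
Reactants: 2 4-(methoxymethoxy)benzaldehyde
Product: 3 [4-(methoxymethoxy)phenyl]methanol
Conditions: NaBH4, MeOH, 0 °C
Reagents that add atoms: none
Why: Borohydride reduction of an aromatic aldehyde is routine and leaves the acetal untouched.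

**Step 3**
Reactants: 3 [4-(methoxymethoxy)phenyl]methanol
Product: 4 1-(bromomethyl)-4-(methoxymethoxy)benzene
Conditions: CBr4, PPh3, CH2Cl2, 0 °C; filtered through a short silica pad and used at once
Reagents that add atoms: carbon tetrabromide, BrC(Br)(Br)Br
Why: The Appel reaction converts the benzylic alcohol through its alkoxyphosphonium salt into the bromide under neutral conditions, so the acid-labile MOM ether should survive.

**Step 4**
Reactants: 5 3-methoxyphenol
Product: 6 1-methoxy-3-(methoxymethoxy)benzene
Conditions: MOMCl, K2CO3, DMF, 0 °C to rt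
Reagents that add atoms: chloromethyl methyl ether, COCCl
Why: Phenoxide O-alkylation with the chloromethyl ether (Williamson-type MOM protection) installs the second ortho-directing group needed for step 5.

**Step 5**
Reactants: 6 1-methoxy-3-(methoxymethoxy)benzene; 4 1-(bromomethyl)-4-(methoxymethoxy)benzene
Product: 8 1-methoxy-3-(methoxymethoxy)-2-[4-(methoxymethoxy)benzyl]benzene, via C2 aryllithium 7 (not isolated)
Conditions: n-BuLi, THF, 0 °C to rt; then CuI (10 mol%), 4, −78 °C to rt
Reagents that add atoms: none
Why: Directed ortho-metalation should remove the C2 hydrogen, the one flanked and chelated by both the OMe and OMOM groups, and the aryllithium should then displace the benzylic bromide in an SN2 alkylation, with catalytic CuI suppressing halogen–lithium exchange and Wurtz coupling.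

**Step 6**
Reactants: 8 1-methoxy-3-(methoxymethoxy)-2-[4-(methoxymethoxy)benzyl]benzene
Product: 9 2-{3-methoxy-5-(methoxymethoxy)-4-[4-(methoxymethoxy)benzyl]phenyl}-4,4,5,5-tetramethyl-1,3,2-dioxaborolane
Conditions: [Ir(OMe)(cod)]2 (1.5 mol%), 4,4′-di-tert-butyl-2,2′-bipyridine (3 mol%), B2pin2 (1.0 equiv), THF, 80 °C
Reagents that add atoms: bis(pinacolato)diboron, CC1(C)OB(B2OC(C)(C)C(C)(C)O2)OC1(C)C
Why: Iridium-catalysed C–H borylation is sterically governed, and C5–H of ring A is the only aryl C–H in 8 without an ortho substituent, every C–H of the para-disubstituted pendant ring being next to a substituent.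

**Step 7**
Reactants: 9 2-{3-methoxy-5-(methoxymethoxy)-4-[4-(methoxymethoxy)benzyl]phenyl}-4,4,5,5-tetramethyl-1,3,2-dioxaborolane
Product: 10 5-iodo-1-methoxy-3-(methoxymethoxy)-2-[4-(methoxymethoxy)benzyl]benzene
Conditions: CuI (10 mol%), 1,10-phenanthroline (20 mol%), KI (1.5 equiv), MeOH/H2O (4:1), air, 80 °C
Reagents that add atoms: potassium iodide, [K+].[I-]
Why: Copper-mediated aerobic iododeboronation proceeds by transmetalation of the aryl group to copper and C–I bond formation at the ipso carbon, so iodine should arrive only at C5, whereas electrophilic iodination would attack the oxygen-activated C4 and C6.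

**Step 8**
Reactants: 11 3-(benzyloxy)benzaldehyde
Product: 12 1-(benzyloxy)-3-ethenylbenzene
Conditions: Ph3PCH3Br, KOtBu, THF, 0 °C to rt
Reagents that add atoms: methyltriphenylphosphonium bromide, C[P+](c1ccccc1)(c1ccccc1)c1ccccc1.[Br-]
Why: Wittig methylenation of a non-enolisable aromatic aldehyde with the unstabilised ylide is reliable, and the benzyl ether is inert to it.

**Step 9**
Reactants: 10 5-iodo-1-methoxy-3-(methoxymethoxy)-2-[4-(methoxymethoxy)benzyl]benzene; 13 1-(benzyloxy)-4-(chloromethyl)benzene (two molecules are incorporated); 12 1-(benzyloxy)-3-ethenylbenzene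
Product: 14 4,6-bis[4-(benzyloxy)benzyl]-5-[(E)-2-(3-(benzyloxy)phenyl)ethenyl]-1-methoxy-3-(methoxymethoxy)-2-[4-(methoxymethoxy)benzyl]benzene
Conditions: 13 (3 equiv), 12 (2 equiv), Pd(OAc)2 (10 mol%), tri(2-furyl)phosphine (22 mol%), norbornene (3 equiv), Cs2CO3 (5 equiv), MeCN, 85 °C, argon
Reagents that add atoms: none
Why: Oxidative addition of the C5–I bond of 10 to zerovalent palladium and exo carbopalladation of norbornene give a norbornylpalladium species with no accessible syn β-hydrogen, which palladates C4 with carbonate assistance to a five-membered palladacycle; 13 then adds oxidatively to give tetravalent palladium, reductive elimination forms the C4–CH2 bond, and the same sequence repeats at C6. With both ortho positions filled, steric pressure drives β-carbon elimination of norbornene, and the resulting divalent arylpalladium inserts styrene 12 and undergoes β-hydride elimination to the (E)-stilbene (Mizoroki–Heck termination). The closest known reaction type is the Catellani ortho,ortho-dialkylation of ortho-unsubstituted aryl iodides with ipso Heck termination, together with the known palladium/norbornene ortho-benzylation of aryl iodides by benzyl chlorides. No ring is closed and no stereocentre is formed; the E geometry of the new alkene is of no consequence because step 10 saturates it. The selectivity needed is one of order and site: both benzylations must precede the Heck event, which norbornene secures because it inserts into the unhindered arylpalladium faster than the styrene and is expelled only once C4 and C6 are both substituted, and the only C–H bonds left on ring A are those at C4 and C6, each beside a small alkoxy oxygen. Chemoselectivity between the two halides rests on the much faster oxidative addition of the aryl iodide than of the benzylic chloride to phosphine-ligated zerovalent palladium.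

**Step 10**
Reactants: 14 4,6-bis[4-(benzyloxy)benzyl]-5-[(E)-2-(3-(benzyloxy)phenyl)ethenyl]-1-methoxy-3-(methoxymethoxy)-2-[4-(methoxymethoxy)benzyl]benzene
Product: 15 4,6-bis(4-hydroxybenzyl)-5-[2-(3-hydroxyphenyl)ethyl]-1-methoxy-3-(methoxymethoxy)-2-[4-(methoxymethoxy)benzyl]benzene
Conditions: H2 (1 atm), 10% Pd/C, EtOAc/MeOH, rt
Reagents that add atoms: none
Why: Heterogeneous catalytic hydrogenation should saturate the disubstituted stilbene double bond and hydrogenolyse the three aryl benzyl ethers in one operation, while the MOM ethers, the aryl methyl ether and the diarylmethane C–C bonds are not cleaved.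

**Step 11**
Reactants: 15 4,6-bis(4-hydroxybenzyl)-5-[2-(3-hydroxyphenyl)ethyl]-1-methoxy-3-(methoxymethoxy)-2-[4-(methoxymethoxy)benzyl]benzene
Product: 16 2,4,6-tris(4-hydroxybenzyl)-3-[2-(3-hydroxyphenyl)ethyl]-5-methoxyphenol (CNP0262401.0)
Conditions: HCl (3 M aq), MeOH/THF, 40 °C
Reagents that add atoms: none
Why: Acid-catalysed acetal exchange with methanol should release both MOM-protected phenols, the formaldehyde unit leaving as dimethoxymethane, while the aryl methyl ether is inert and the fully substituted ring A offers no site for hydroxymethylation.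

**Compound list**
1 | 4-hydroxybenzaldehyde | O=Cc1ccc(O)cc1 | starting material
2 | 4-(methoxymethoxy)benzaldehyde | COCOc1ccc(C=O)cc1 | intermediate
3 | [4-(methoxymethoxy)phenyl]methanol | COCOc1ccc(CO)cc1 | intermediate
4 | 1-(bromomethyl)-4-(methoxymethoxy)benzene | COCOc1ccc(CBr)cc1 | intermediate
5 | 3-methoxyphenol | COc1cccc(O)c1 | starting material
6 | 1-methoxy-3-(methoxymethoxy)benzene | COCOc1cccc(OC)c1 | intermediate
7 | [2-methoxy-6-(methoxymethoxy)phenyl]lithium | [Li]c1c(OC)cccc1OCOC | intermediate
8 | 1-methoxy-3-(methoxymethoxy)-2-[4-(methoxymethoxy)benzyl]benzene | COCOc1ccc(Cc2c(OC)cccc2OCOC)cc1 | intermediate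
9 | 2-{3-methoxy-5-(methoxymethoxy)-4-[4-(methoxymethoxy)benzyl]phenyl}-4,4,5,5-tetramethyl-1,3,2-dioxaborolane | COCOc1ccc(Cc2c(OC)cc(B3OC(C)(C)C(C)(C)O3)cc2OCOC)cc1 | intermediate
10 | 5-iodo-1-methoxy-3-(methoxymethoxy)-2-[4-(methoxymethoxy)benzyl]benzene | COCOc1ccc(Cc2c(OC)cc(I)cc2OCOC)cc1 | intermediate
11 | 3-(benzyloxy)benzaldehyde | O=Cc1cccc(OCc2ccccc2)c1 | starting material
12 | 1-(benzyloxy)-3-ethenylbenzene | C=Cc1cccc(OCc2ccccc2)c1 | intermediate
13 | 1-(benzyloxy)-4-(chloromethyl)benzene | ClCc1ccc(OCc2ccccc2)cc1 | starting material
14 | 4,6-bis[4-(benzyloxy)benzyl]-5-[(E)-2-(3-(benzyloxy)phenyl)ethenyl]-1-methoxy-3-(methoxymethoxy)-2-[4-(methoxymethoxy)benzyl]benzene | COc1c(Cc2ccc(OCOC)cc2)c(OCOC)c(Cc2ccc(OCc3ccccc3)cc2)c(/C=C/c2cccc(OCc3ccccc3)c2)c1Cc1ccc(OCc2ccccc2)cc1 | intermediate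
15 | 4,6-bis(4-hydroxybenzyl)-5-[2-(3-hydroxyphenyl)ethyl]-1-methoxy-3-(methoxymethoxy)-2-[4-(methoxymethoxy)benzyl]benzene | COc1c(Cc2ccc(OCOC)cc2)c(OCOC)c(Cc2ccc(O)cc2)c(CCc2cccc(O)c2)c1Cc1ccc(O)cc1 | intermediate
16 | 2,4,6-tris(4-hydroxybenzyl)-3-[2-(3-hydroxyphenyl)ethyl]-5-methoxyphenol | COc1c(Cc2ccc(O)cc2)c(O)c(Cc2ccc(O)cc2)c(CCc2cccc(O)c2)c1Cc1ccc(O)cc1 | target

**Step count**
Total: 11 steps. Longest linear sequence: 9 steps (steps 1, 2, 3, 5, 6, 7, 9, 10, 11).

**Steps most likely to fail**

Step 9. Palladation of the C4 and C6 hydrogens, each wedged between the palladium-bearing carbon and an alkoxy group, may be slow. Norbornene could then be lost early, so that Heck coupling after no or one benzylation, ipso reduction, or cyclisation of the arylpalladium onto a newly attached benzyl ring would compete; the benzylic chloride may also be consumed by its own oxidative addition. Fallback: setting out from 10, the order of bond formation is reversed and the C4 and C6 benzyls are brought in by cross-coupling at the two electronically most activated positions. Styrene 12 is hydroborated with 9-BBN (THF, rt) to 9-{2-[3-(benzyloxy)phenyl]ethyl}-9-borabicyclo[3.3.1]nonane F1, which is coupled with 10 in a B-alkyl Suzuki–Miyaura reaction (PdCl2(dppf), aqueous K3PO4, THF/DMF, 60 °C) to give 5-{2-[3-(benzyloxy)phenyl]ethyl}-1-methoxy-3-(methoxymethoxy)-2-[4-(methoxymethoxy)benzyl]benzene F2. N-Bromosuccinimide (2 equiv, MeCN, 0 °C) should brominate C4 and C6, each ortho to one ring oxygen and para to the other, to give the 4,6-dibromide of this bibenzyl F3. Chloride 13 is converted with zinc dust and LiCl in THF into 4-(benzyloxy)benzylzinc chloride F4, and a double Negishi coupling (Pd(OAc)2, SPhos, THF, 60 °C) should give the fully substituted bibenzyl tris(benzyl ether) F5. Hydrogenolysis of F5 under the conditions of step 10 rejoins the route at 15.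

Step 5. Halogen–lithium exchange between the aryllithium and the electron-rich benzylic bromide, followed by Wurtz-type homocoupling, or decomposition of the labile bromide before it is alkylated, may erode the C2 benzylation. Fallback: setting out from 6 (lithiated to 7 as in step 5) and aldehyde 2, addition of the aryllithium to the carbonyl group at −78 °C should give [2-methoxy-6-(methoxymethoxy)phenyl][4-(methoxymethoxy)phenyl]methanol F6. This doubly activated benzhydrol is deoxygenated by ionic hydrogenation (Et3SiH, a few equivalents of CF3CO2H, CH2Cl2, −20 °C), conditions under which the stabilised cation should form well before an aryl MOM ether is cleaved, and the route is rejoined at 8. Steps 2 and 3 are then not needed.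

Step 7. Protodeboronation, or copper-mediated transfer of methoxide or hydroxide in place of iodide, may outrun the iododeboronation. Fallback: setting out from 9, bromodeboronation with stoichiometric CuBr2 (MeOH/H2O, 80 °C) should give 5-bromo-1-methoxy-3-(methoxymethoxy)-2-[4-(methoxymethoxy)benzyl]benzene F7. A copper-catalysed aromatic Finkelstein exchange (CuI, NaI, trans-N,N′-dimethylcyclohexane-1,2-diamine, dioxane, 110 °C) then converts the bromide into the iodide and rejoins the route at 10.

**Further compounds**
F1 | step 9 | 9-{2-[3-(benzyloxy)phenyl]ethyl}-9-borabicyclo[3.3.1]nonane | C(Cc1cccc(OCc2ccccc2)c1)B1C2CCCC1CCC2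
F2 | step 9 | 5-{2-[3-(benzyloxy)phenyl]ethyl}-1-methoxy-3-(methoxymethoxy)-2-[4-(methoxymethoxy)benzyl]benzene | COCOc1ccc(Cc2c(OC)cc(CCc3cccc(OCc4ccccc4)c3)cc2OCOC)cc1
F3 | step 9 | 5-{2-[3-(benzyloxy)phenyl]ethyl}-4,6-dibromo-1-methoxy-3-(methoxymethoxy)-2-[4-(methoxymethoxy)benzyl]benzene | COCOc1ccc(Cc2c(OC)c(Br)c(CCc3cccc(OCc4ccccc4)c3)c(Br)c2OCOC)cc1
F4 | step 9 | 4-(benzyloxy)benzylzinc chloride | Cl[Zn]Cc1ccc(OCc2ccccc2)cc1
F5 | step 9 | 4,6-bis[4-(benzyloxy)benzyl]-5-{2-[3-(benzyloxy)phenyl]ethyl}-1-methoxy-3-(methoxymethoxy)-2-[4-(methoxymethoxy)benzyl]benzene | COc1c(Cc2ccc(OCOC)cc2)c(OCOC)c(Cc2ccc(OCc3ccccc3)cc2)c(CCc2cccc(OCc3ccccc3)c2)c1Cc1ccc(OCc2ccccc2)cc1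
F6 | step 5 | [2-methoxy-6-(methoxymethoxy)phenyl][4-(methoxymethoxy)phenyl]methanol | COCOc1ccc(C(O)c2c(OC)cccc2OCOC)cc1
F7 | step 7 | 5-bromo-1-methoxy-3-(methoxymethoxy)-2-[4-(methoxymethoxy)benzyl]benzene | COCOc1ccc(Cc2c(OC)cc(Br)cc2OCOC)cc1
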